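**Retrosynthetic overview**
- The target is disconnected to a 3α,4α:9α,10α-bis-epoxy-8α-ol plus two molecules of (Z)-hex-2-enoic acid: one reductive, acylative double epoxide opening gives both ester C–O bonds and the C4–H and C10–H bonds (new step).
- The bis-epoxide comes from a trienol by double α-face epoxidation, the key C–O bond formation (C3–O and C9–O).
- The trienol comes from a trienone by hydride reduction at C8; the trienone comes from a dienone by enolate alkenylation (C7–isopropenyl).
- The dienone comes from (S)-Wieland–Miescher ketone by methylenation and alkene isomerisation; the (Z)-acid comes from hex-2-ynoic acid.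
- Rings A and B are bought preformed; the only rings made are the two oxiranes, formed together and opened together.

Assumption: compound 1 is bought as the enantiopure (S) ketone; eremophilane numbering is used (ring A = C1–C5 and C10, ring B = C5–C10, C14 = methyl on C5, C15 = methyl on C4, C11–C13 = isopropenyl on C7), β means the face of C14, and Cp = η5-C5H5.

**Step 1**
Reactants: 1 (S)-(+)-Wieland–Miescher ketone
Product: 2 (4aR)-4a-methyl-5-methylidene-4,4a,5,6,7,8-hexahydronaphthalen-2(3H)-one
Conditions: Ph3PCH3Br (1.2 equiv), KOt-Bu, THF, 0 °C → rt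
Reagents that add atoms: methyltriphenylphosphonium bromide, C[P+](c1ccccc1)(c1ccccc1)c1ccccc1.[Br-]
Why: Wittig methylenation, in which the non-conjugated C4 ketone is more electrophilic than the enone carbonyl and reacts first; no stereocentre is touched.

**Step 2**
Reactants: 2 (4aR)-4a-methyl-5-methylidene-4,4a,5,6,7,8-hexahydronaphthalen-2(3H)-one
Product: 3 (4aR)-4a,5-dimethyl-4,4a,7,8-tetrahydronaphthalen-2(3H)-one
Conditions: RhCl3·3H2O (5 mol %), EtOH, 80 °C
Reagents that add atoms: none
Why: Metal-hydride alkene isomerisation moves the exocyclic alkene to the trisubstituted C3=C4 position, and the quaternary C5 blocks migration past it.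

**Step 3**
Reactants: 3 (4aR)-4a,5-dimethyl-4,4a,7,8-tetrahydronaphthalen-2(3H)-one
Product: 6 7βH-eremophila-3,9,11-trien-8-one, via lithium dienolate 4 (not isolated), via chlorozinc dienolate 5 (not isolated)
Conditions: LiN(SiMe3)2, THF, −78 °C; ZnCl2, −78 → 0 °C; 2-bromopropene, Pd(P(t-Bu)3)2 (5 mol %), rt; aq. NH4Cl
Reagents that add atoms: 2-bromopropene, C=C(C)Br
Why: Negishi-type palladium-catalysed α-alkenylation of a ketone enolate, in which kinetic α′-deprotonation gives the cross-conjugated enolate regiospecifically, the weakly basic zinc enolate spares the product C7–H, and the C7–C11 bond forms on the α face, anti to the axial C14 methyl, to give the equatorial isopropenyl epimer.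

**Step 4**
Reactants: 6 7βH-eremophila-3,9,11-trien-8-one
Product: 7 7βH-eremophila-3,9,11-trien-8α-ol
Conditions: LiBH(s-Bu)3, THF, −78 °C; then H2O
Reagents that add atoms: none
Why: Bulky trialkylborohydride 1,2-reduction (the β,β-disubstituted enone resists conjugate reduction) delivers hydride equatorially from the β face and gives the pseudo-axial 8α-alcohol cis to the isopropenyl group, as in LiBH(s-Bu)3 and KBH(s-Bu)3 reductions of steroidal 4-en-3-ones to 3α-ols.

**Step 5**
Reactants: 7 7βH-eremophila-3,9,11-trien-8α-ol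
Product: 8 3α,4α:9α,10α-diepoxy-7βH-eremophil-11-en-8α-ol
Conditions: mCPBA (2.1 equiv), NaHCO3, CH2Cl2, −20 → 0 °C; aq. Na2S2O3 work-up
Reagents that add atoms: mCPBA (3-chloroperoxybenzoic acid), O=C(OO)c1cccc(Cl)c1
Why: Prilezhaev epoxidation attacks both trisubstituted ring alkenes on the α face (anti to the axial C14 methyl, and for C9=C10 also directed by the cis 8α-OH, the Henbest effect), which fixes the C3–O and C9–O bonds, while the less electron-rich 1,1-disubstituted isopropenyl alkene reacts more slowly.

**Step 6**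
Reactants: 9 hex-2-ynoic acid
Product: 10 (Z)-hex-2-enoic acid
Conditions: H2 (1 atm), Pd/CaCO3 poisoned with Pb(OAc)2, quinoline, EtOAc, rt
Reagents that add atoms: none
Why: Lindlar semihydrogenation adds H2 syn to the alkyne on the poisoned palladium surface and stops at the Z alkene.

**Step 7**
Reactants: 8 3α,4α:9α,10α-diepoxy-7βH-eremophil-11-en-8α-ol; 10 (Z)-hex-2-enoic acid (two molecules are consumed, one per ester)
Product: 13 8α-hydroxy-7βH,10αH-eremophil-11-ene-3α,9α-diyl bis[(2Z)-hex-2-enoate], via (Z)-hex-2-enoyl chloride 11 (not isolated), via 3,9-bis-O-[Cp2TiCl] alkoxide 12 (not isolated)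
Conditions: (a) 10 (2.4 equiv), Me2C=C(Cl)NMe2 (2.3 equiv), CH2Cl2, 0 °C → rt; (b) 8, Cp2TiCl2 (2.2 equiv), Mn, 1,4-cyclohexadiene (10 equiv), THF, rt, then filter from Mn; (c) solution of 11 from (a), −20 → 0 °C; aq. NaHCO3
Reagents that add atoms: (Z)-hex-2-enoic acid, the second equivalent of 10 that supplies the second ester, CCC/C=C\C(=O)O
Why: Proposed new method: trivalent titanium (Cp2TiCl) opens both α-epoxides by homolysis of the C–O bond at the more substituted carbon, the tertiary C4 and C10 radicals take H from 1,4-cyclohexadiene on the α face (axial, anti to the axial C14 methyl) to set 4β-methyl and the trans ring fusion, and each of the two O–Ti bonds is then cleaved by one molecule of acyl chloride 11 instead of a proton or silyl source (returning Cp2TiCl2 without any amine base that could isomerise the Z-enoate), so only the former epoxide oxygens O3 and O9 are esterified and the axial 8α-OH stays free; the closest known reaction type is the Nugent–RajanBabu Cp2TiCl reductive epoxide opening and its catalytic versions with collidinium chloride or Me3SiCl cleavage of the Ti–O bond.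

**Compound list**
1 | (S)-(+)-Wieland–Miescher ketone, (8aS)-8a-methyl-3,4,8,8a-tetrahydronaphthalene-1,6(2H,7H)-dione | C[C@]12CCC(=O)C=C1CCCC2=O | starting material
2 | (4aR)-4a-methyl-5-methylidene-4,4a,5,6,7,8-hexahydronaphthalen-2(3H)-one | C=C1CCCC2=CC(=O)CC[C@]12C | intermediate
3 | (4aR)-4a,5-dimethyl-4,4a,7,8-tetrahydronaphthalen-2(3H)-one (11,12,13-trinoreremophila-3,9-dien-8-one) | CC1=CCCC2=CC(=O)CC[C@]12C | intermediate
4 | lithium (4aR)-4a,5-dimethyl-4,4a,7,8-tetrahydronaphthalen-2-olate (C7=C8–OLi dienolate of 3) | CC1=CCCC2=CC([O-])=CC[C@]12C.[Li+] | intermediate (not isolated)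
5 | chlorozinc dienolate of 3 (C7=C8–OZnCl) | CC1=CCCC2=CC(O[Zn]Cl)=CC[C@]12C | intermediate (not isolated)
6 | 7βH-eremophila-3,9,11-trien-8-one, (3S,4aR)-4a,5-dimethyl-3-(prop-1-en-2-yl)-4,4a,7,8-tetrahydronaphthalen-2(3H)-one | C=C(C)[C@@H]1C[C@]2(C)C(C)=CCCC2=CC1=O | intermediate
7 | 7βH-eremophila-3,9,11-trien-8α-ol, (2S,3S,4aR)-4a,5-dimethyl-3-(prop-1-en-2-yl)-2,3,4,4a,7,8-hexahydronaphthalen-2-ol | C=C(C)[C@@H]1C[C@]2(C)C(C)=CCCC2=C[C@@H]1O | intermediate
8 | (3R,4S,5R,7S,8R,9R,10S)-3α,4α:9α,10α-diepoxy-7βH-eremophil-11-en-8α-ol | C=C(C)[C@@H]1C[C@]2(C)[C@]3(C)O[C@@H]3CC[C@]24O[C@@H]4[C@@H]1O | intermediate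
9 | hex-2-ynoic acid | CCCC#CC(=O)O | starting material
10 | (Z)-hex-2-enoic acid | CCC/C=C\C(=O)O | intermediate
11 | (Z)-hex-2-enoyl chloride | CCC/C=C\C(=O)Cl | intermediate (not isolated)
12 | 3α,9α-bis[chlorobis(cyclopentadienyl)titanoxy]-7βH,10αH-eremophil-11-en-8α-ol | C=C(C)[C@@H]1C[C@]2(C)[C@@H](C)[C@H](O[Ti](Cl)(C3C=CC=C3)C3C=CC=C3)CC[C@H]2[C@H](O[Ti](Cl)(C3C=CC=C3)C3C=CC=C3)[C@@H]1O | intermediate (not isolated)
13 | (3R,4R,5R,7S,8R,9S,10R)-8α-hydroxy-7βH,10αH-eremophil-11-ene-3α,9α-diyl bis[(2Z)-hex-2-enoate] | C=C(C)[C@@H]1C[C@]2(C)[C@@H](C)[C@H](OC(=O)/C=C\CCC)CC[C@H]2[C@H](OC(=O)/C=C\CCC)[C@@H]1O | target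

**Count**
Total steps: 7. Longest linear sequence: 6 (steps 1, 2, 3, 4, 5, 7).

**Steps most likely to fail**

Step 7 (the new step). The risks are acylation of the free 8α-OH after Ti–O exchange, side reactions of the enoyl chloride with residual trivalent titanium, and imperfect face selectivity of H transfer at C10. Fallback, from 8 back to 13, with known chemistry: both epoxides are opened under the established stoichiometric conditions (Cp2TiCl2/Mn, 1,4-cyclohexadiene, THF, rt) and the titanium alkoxides are hydrolysed on aqueous acidic work-up to the free triol 7βH,10αH-eremophil-11-ene-3α,8α,9α-triol F1. The two equatorial hydroxyls of F1 are then esterified under steric control with 10 (2.2 equiv, EDC·HCl, DMAP 0.2 equiv, CH2Cl2, −20 → 0 °C), the axial, doubly flanked 8α-OH reacting last, to give 13.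

Step 3. Intermolecular α′-alkenylation of a cross-conjugated enone enolate has little precedent; γ-coupling or isomerisation of the isopropenyl group into conjugation may compete. Fallback, from 3 back to 6, by an aldol/Peterson sequence: the chlorozinc dienolate 5 (LiN(SiMe3)2, then ZnCl2, THF, −78 °C) is added to (trimethylsilyl)acetone at −78 °C and quenched cold with AcOH. This gives the β-hydroxysilane 11-hydroxy-12-(trimethylsilyl)-7βH-eremophila-3,9-dien-8-one F2 (either C11 epimer), the C7–C11 bond again forming on the α face. Acid-promoted Peterson elimination (cat. H2SO4, THF, 0 °C) can place the alkene only between C11 and the silylated C12, and gives 6 with C7 untouched.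

Step 5. Over-oxidation of the isopropenyl group or acid-promoted opening of the epoxy alcohol can lower the yield of the bis-epoxide. Fallback, from 7 back to 8: hydroxyl-directed epoxidation with VO(acac)2 (2 mol %) and t-BuOOH (toluene, 0 °C) first converts only the allylic C9=C10 alkene into 9α,10α-epoxy-7βH-eremophila-3,11-dien-8α-ol F3. One equivalent of mCPBA (NaHCO3, CH2Cl2, −20 °C) then only has to choose between the trisubstituted ring-A alkene and the isopropenyl group, and gives 8.

**Further compounds**
F1 | step 7 | 7βH,10αH-eremophil-11-ene-3α,8α,9α-triol | C=C(C)[C@@H]1C[C@]2(C)[C@@H](C)[C@H](O)CC[C@H]2[C@H](O)[C@@H]1O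
F2 | step 3 | 11-hydroxy-12-(trimethylsilyl)-7βH-eremophila-3,9-dien-8-one (C11 epimers) | CC(O)(C[Si](C)(C)C)[C@@H]1C[C@]2(C)C(C)=CCCC2=CC1=O
F3 | step 5 | 9α,10α-epoxy-7βH-eremophila-3,11-dien-8α-ol | C=C(C)[C@@H]1C[C@]2(C)C(C)=CCC[C@]24O[C@@H]4[C@@H]1O
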